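**Plan**

- Retrosynthesis first removes the benzyl and pivaloyl groups, then cuts the stilbene bond between ring D (C6') and the styryl carbon (Heck), then the C4–C4a bond of pyran ring C (epoxy-arene Friedel–Crafts), then the O1–C2 aryl ether (Mitsunobu), and finally the C3–C4 epoxide and the chalcone C=C (Claisen–Schmidt).
- The enabling feature is that C4 is a diarylmethine carrying ring D and bonded to ring A carbon C4a, which lies para to the C7 oxygen and ortho to O1, while the 3-hydroxyl is trans to ring D. This is the pattern left when an arene opens a C3–C4 trans-epoxide from the back at its benzylic carbon.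
- Forward: the ring D aldehyde and the ring B ketone give the C2–C3–C4 chain; reduction and epoxidation follow; ring A is attached through O1; ring C closes at C4–C4a; ring E is added by Heck coupling; deprotection ends the route.
- Stereochemistry: the L-(+)-tartrate kinetic-resolution epoxidation fixes C3 and the provisional centres C2 and C4. C2 is then inverted in the Mitsunobu step and C4 is inverted in the ring closure, which gives the 2,3-cis-3,4-trans (2R,3R,4R) array. The E-alkene comes from the Heck reaction.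

Key step: step 8

Remarks: flavan locants (O1, C2 bearing ring B, C3, C4 bearing ring D, C4a/C8a of ring A, primed locants on ring D, ring E = catechol ring) are used for open-chain compounds as well. Assumption: 3,4-diacetoxystyrene, used only in one fallback, is taken to be purchasable.

**Route**

Step 1
Reactants: 1 5-bromoresorcinol
Product: 2 1,3-bis(benzyloxy)-5-bromobenzene
Conditions: BnBr (2.3 equiv), K2CO3, DMF, 50 °C
Reagents that add atoms: benzyl bromide BrCc1ccccc1
Why: Williamson ether synthesis on both phenoxides should be clean because the aryl bromide is inert to carbonate and to benzyl bromide.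

Step 2
Reactants: 2 1,3-bis(benzyloxy)-5-bromobenzene
Product: 4 2,4-bis(benzyloxy)-6-bromobenzaldehyde, via aryl iminium chloride 3 (not isolated)
Conditions: POCl3, DMF, 0 → 70 °C; then H2O, 0 °C → rt
Reagents that add atoms: N,N-dimethylformamide CN(C)C=O; water O
Why: Vilsmeier–Haack formylation of 3,5-dialkoxybromobenzenes is expected at the carbon para to one ether, ortho to the other and next to bromine (the carbon between the two ethers being the most hindered), and the iminium salt is hydrolysed on aqueous work-up.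

Step 3
Reactants: 4 2,4-bis(benzyloxy)-6-bromobenzaldehyde; 5 4'-hydroxyacetophenone
Product: 7 (E)-3-[2,4-bis(benzyloxy)-6-bromophenyl]-1-(4-hydroxyphenyl)prop-2-en-1-one, via aldol adduct 6 (not isolated)
Conditions: KOH (50% aq.), EtOH, rt; then dilute HCl to pH 5
Reagents that add atoms: none
Why: Claisen–Schmidt condensation of the ketone enolate (the phenol being carried as its phenoxide) with the non-enolisable aldehyde, followed by E1cB dehydration, should give the conjugated (E)-chalcone as the thermodynamic product.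

Step 4
Reactants: 7 (E)-3-[2,4-bis(benzyloxy)-6-bromophenyl]-1-(4-hydroxyphenyl)prop-2-en-1-one
Product: 8 4-[(E)-3-(2,4-bis(benzyloxy)-6-bromophenyl)prop-2-enoyl]phenyl pivalate
Conditions: PivCl, Et3N, DMAP (5 mol %), CH2Cl2, 0 °C → rt
Reagents that add atoms: pivaloyl chloride CC(C)(C)C(Cl)=O
Why: DMAP-catalysed O-acylation of the only free hydroxyl installs an ester that makes ring B electron-poor for the later steps and is hindered enough to survive borohydride, titanium alkoxide and amine bases.

Step 5
Reactants: 8 4-[(E)-3-(2,4-bis(benzyloxy)-6-bromophenyl)prop-2-enoyl]phenyl pivalate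
Product: 9 racemic 4-[(E)-3-(2,4-bis(benzyloxy)-6-bromophenyl)-1-hydroxyprop-2-en-1-yl]phenyl pivalate
Conditions: NaBH4, CeCl3·7H2O, MeOH/THF, −20 °C; NaHCO3 quench
Reagents that add atoms: none
Why: Luche reduction delivers hydride 1,2 to the enone carbonyl and should spare the C=C bond, the aryl bromide and the aryl pivalate, giving the racemic allylic alcohol.

Step 6
Reactants: 9 racemic 4-[(E)-3-(2,4-bis(benzyloxy)-6-bromophenyl)-1-hydroxyprop-2-en-1-yl]phenyl pivalate
Product: 10 4-[(S)-{(2S,3S)-3-[2,4-bis(benzyloxy)-6-bromophenyl]oxiran-2-yl}(hydroxy)methyl]phenyl pivalate (erythro)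
Conditions: Ti(OiPr)4 (0.2 equiv), L-(+)-DIPT (0.24 equiv), t-BuOOH (0.45 equiv, in decane), 4 Å MS, CH2Cl2, −20 °C; NaOH/brine work-up, Et3N-deactivated silica
Reagents that add atoms: tert-butyl hydroperoxide CC(C)(C)OO
Why: In this Sharpless kinetic resolution the L-(+)-tartrate catalyst is expected to epoxidise only the (R)-enantiomer of 9 (the spatial counterpart of the fast-reacting series of alkyl carbinols, the descriptor differing because aryl outranks vinyl), from the face that gives the erythro epoxy alcohol, so C3 and the provisional configurations at C2 and C4 are set by the ligand, and the unreacted (S)-alcohol is separated.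

Step 7
Reactants: 10 4-[(S)-{(2S,3S)-3-[2,4-bis(benzyloxy)-6-bromophenyl]oxiran-2-yl}(hydroxy)methyl]phenyl pivalate; 11 3-(benzyloxy)phenol
Product: 12 4-[(R)-[3-(benzyloxy)phenoxy]{(2R,3S)-3-[2,4-bis(benzyloxy)-6-bromophenyl]oxiran-2-yl}methyl]phenyl pivalate
Conditions: PPh3, DIAD, toluene, 0 °C → rt
Reagents that add atoms: none
Why: In this Mitsunobu etherification the phenol displaces the oxyphosphonium of the benzylic alcohol by SN2 with inversion at C2 (S to R), the electron-poor pivaloyloxyphenyl ring disfavouring ionisation and the neutral medium sparing the epoxide, whose C2 descriptor changes only because the ranking of its neighbours changes.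

Step 8
Reactants: 12 4-[(R)-[3-(benzyloxy)phenoxy]{(2R,3S)-3-[2,4-bis(benzyloxy)-6-bromophenyl]oxiran-2-yl}methyl]phenyl pivalate
Product: 13 4-[(2R,3R,4R)-7-(benzyloxy)-4-[2,4-bis(benzyloxy)-6-bromophenyl]-3-hydroxychroman-2-yl]phenyl pivalate (2,3-cis-3,4-trans)
Conditions: BF3·OEt2 (0.2 equiv), CH2Cl2, −78 → −40 °C; Et3N quench
Reagents that add atoms: none
Why: The Lewis acid polarises the epoxide C4–O bond, which is benzylic to ring D and loosened further by its ortho and para benzyloxy groups, and ring A carbon C4a attacks C4 from the side opposite the departing oxygen, after which the arenium ion loses its proton and the C3 oxygen becomes the hydroxyl. The closest known reaction type is the acid-mediated intramolecular Friedel–Crafts epoxy-arene cyclisation of aryl 3-arylglycidyl ethers to trans-4-arylchroman-3-ols. Pyran ring C closes in the 6-endo mode through the C4–C4a bond, because the 5-exo alternative at C3 has no benzylic stabilisation and is deactivated by the oxygen on C2. The new stereocentre C4 is controlled by backside opening of the trans-epoxide set in step 6, which places ring D trans to the 3-hydroxyl, while C2 and C3 are not touched. The step needs attack by the ring A carbon para to the benzyloxy group, not by the one between the two oxygens, an intact C2–O bond, and capture of C4 before any hydride shift. Sterics and para-alkoxy activation should secure the first, the electron-poor ring B pivalate the second, and the low temperature, substoichiometric acid and proximity of the tethered arene the third.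

Step 9
Reactants: 14 3,4-bis(benzyloxy)benzaldehyde
Product: 15 3,4-bis(benzyloxy)styrene
Conditions: Ph3PCH3Br, KOt-Bu, THF, 0 °C → rt
Reagents that add atoms: methyltriphenylphosphonium bromide C[P+](c1ccccc1)(c1ccccc1)c1ccccc1.[Br-]
Why: Wittig methylenation of an aromatic aldehyde with the unstabilised ylide is reliable and leaves the benzyl ethers untouched.

Step 10
Reactants: 13 4-[(2R,3R,4R)-7-(benzyloxy)-4-[2,4-bis(benzyloxy)-6-bromophenyl]-3-hydroxychroman-2-yl]phenyl pivalate; 15 3,4-bis(benzyloxy)styrene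
Product: 16 4-[(2R,3R,4R)-7-(benzyloxy)-4-{2,4-bis(benzyloxy)-6-[(E)-3,4-bis(benzyloxy)styryl]phenyl}-3-hydroxychroman-2-yl]phenyl pivalate
Conditions: Pd2(dba)3 (5 mol %), P(t-Bu)3·HBF4 (12 mol %), Cy2NMe, 1,4-dioxane, 90 °C
Reagents that add atoms: none
Why: In this Heck reaction, oxidative addition of the C6' bromide to zerovalent palladium, syn insertion of the styrene at its terminal carbon and syn β-hydride elimination should give the (E)-stilbene, the bulky electron-rich phosphine being chosen because the bromide sits ortho to the flavanyl group.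

Step 11
Reactants: 16 4-[(2R,3R,4R)-7-(benzyloxy)-4-{2,4-bis(benzyloxy)-6-[(E)-3,4-bis(benzyloxy)styryl]phenyl}-3-hydroxychroman-2-yl]phenyl pivalate
Product: 17 (2R,3R,4R)-7-(benzyloxy)-4-{2,4-bis(benzyloxy)-6-[(E)-3,4-bis(benzyloxy)styryl]phenyl}-2-(4-hydroxyphenyl)chroman-3-ol
Conditions: NaOMe (2 equiv), MeOH/THF, 0 °C → rt; aq. NH4Cl
Reagents that add atoms: none
Why: Methoxide transesterification cleaves the aryl pivalate far faster than it could affect the benzyl ethers, and cold, short exposure should keep the ring B phenoxide from opening the pyran ring at C2.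

Step 12
Reactants: 17 (2R,3R,4R)-7-(benzyloxy)-4-{2,4-bis(benzyloxy)-6-[(E)-3,4-bis(benzyloxy)styryl]phenyl}-2-(4-hydroxyphenyl)chroman-3-ol
Product: 18 (2R,3R,4R)-4-{2-[(E)-2-(3,4-dihydroxyphenyl)ethenyl]-4,6-dihydroxyphenyl}-2-(4-hydroxyphenyl)chromane-3,7-diol (CNP0170061.2)
Conditions: BCl3 (excess), pentamethylbenzene (excess), CH2Cl2, −78 °C; then MeOH
Reagents that add atoms: none
Why: In this Lewis-acid debenzylation BCl3 activates each aryl benzyl ether and pentamethylbenzene traps the benzyl cation as a non-basic scavenger, so the stilbene and the electron-rich rings should not be benzylated, no hydrogenation touches the alkene, and the three stereocentres are not involved.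

**Compound list**

1 | 5-bromoresorcinol | Oc1cc(O)cc(Br)c1 | starting material
2 | 1,3-bis(benzyloxy)-5-bromobenzene | Brc1cc(OCc2ccccc2)cc(OCc2ccccc2)c1 | intermediate
3 | [2,4-bis(benzyloxy)-6-bromophenyl]methylidene(dimethyl)iminium chloride | C[N+](C)=Cc1c(OCc2ccccc2)cc(OCc2ccccc2)cc1Br.[Cl-] | intermediate (not isolated)
4 | 2,4-bis(benzyloxy)-6-bromobenzaldehyde | O=Cc1c(OCc2ccccc2)cc(OCc2ccccc2)cc1Br | intermediate
5 | 4'-hydroxyacetophenone | CC(=O)c1ccc(O)cc1 | starting material
6 | 3-[2,4-bis(benzyloxy)-6-bromophenyl]-3-hydroxy-1-(4-hydroxyphenyl)propan-1-one (racemic aldol adduct) | O=C(CC(O)c1c(OCc2ccccc2)cc(OCc2ccccc2)cc1Br)c1ccc(O)cc1 | intermediate (not isolated)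
7 | (E)-3-[2,4-bis(benzyloxy)-6-bromophenyl]-1-(4-hydroxyphenyl)prop-2-en-1-one | O=C(/C=C/c1c(OCc2ccccc2)cc(OCc2ccccc2)cc1Br)c1ccc(O)cc1 | intermediate
8 | 4-[(E)-3-(2,4-bis(benzyloxy)-6-bromophenyl)prop-2-enoyl]phenyl pivalate | CC(C)(C)C(=O)Oc1ccc(cc1)C(=O)/C=C/c1c(OCc2ccccc2)cc(OCc2ccccc2)cc1Br | intermediate
9 | racemic 4-[(E)-3-(2,4-bis(benzyloxy)-6-bromophenyl)-1-hydroxyprop-2-en-1-yl]phenyl pivalate | CC(C)(C)C(=O)Oc1ccc(cc1)C(O)/C=C/c1c(OCc2ccccc2)cc(OCc2ccccc2)cc1Br | intermediate
10 | 4-[(S)-{(2S,3S)-3-[2,4-bis(benzyloxy)-6-bromophenyl]oxiran-2-yl}(hydroxy)methyl]phenyl pivalate | CC(C)(C)C(=O)Oc1ccc(cc1)[C@H](O)[C@@H]1O[C@H]1c1c(OCc2ccccc2)cc(OCc2ccccc2)cc1Br | intermediate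
11 | 3-(benzyloxy)phenol | Oc1cccc(OCc2ccccc2)c1 | starting material
12 | 4-[(R)-[3-(benzyloxy)phenoxy]{(2R,3S)-3-[2,4-bis(benzyloxy)-6-bromophenyl]oxiran-2-yl}methyl]phenyl pivalate | CC(C)(C)C(=O)Oc1ccc(cc1)[C@@H](Oc1cccc(OCc2ccccc2)c1)[C@@H]1O[C@H]1c1c(OCc2ccccc2)cc(OCc2ccccc2)cc1Br | intermediate (key-step precursor)
13 | 4-[(2R,3R,4R)-7-(benzyloxy)-4-[2,4-bis(benzyloxy)-6-bromophenyl]-3-hydroxychroman-2-yl]phenyl pivalate | CC(C)(C)C(=O)Oc1ccc(cc1)[C@H]1Oc2cc(OCc3ccccc3)ccc2[C@H](c2c(OCc3ccccc3)cc(OCc3ccccc3)cc2Br)[C@H]1O | intermediate (key-step product)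
14 | 3,4-bis(benzyloxy)benzaldehyde | O=Cc1ccc(OCc2ccccc2)c(OCc2ccccc2)c1 | starting material
15 | 3,4-bis(benzyloxy)styrene | C=Cc1ccc(OCc2ccccc2)c(OCc2ccccc2)c1 | intermediate
16 | 4-[(2R,3R,4R)-7-(benzyloxy)-4-{2,4-bis(benzyloxy)-6-[(E)-3,4-bis(benzyloxy)styryl]phenyl}-3-hydroxychroman-2-yl]phenyl pivalate | CC(C)(C)C(=O)Oc1ccc(cc1)[C@H]1Oc2cc(OCc3ccccc3)ccc2[C@H](c2c(OCc3ccccc3)cc(OCc3ccccc3)cc2/C=C/c2ccc(OCc3ccccc3)c(OCc3ccccc3)c2)[C@H]1O | intermediate
17 | (2R,3R,4R)-7-(benzyloxy)-4-{2,4-bis(benzyloxy)-6-[(E)-3,4-bis(benzyloxy)styryl]phenyl}-2-(4-hydroxyphenyl)chroman-3-ol | Oc1ccc(cc1)[C@H]1Oc2cc(OCc3ccccc3)ccc2[C@H](c2c(OCc3ccccc3)cc(OCc3ccccc3)cc2/C=C/c2ccc(OCc3ccccc3)c(OCc3ccccc3)c2)[C@H]1O | intermediate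
18 | (2R,3R,4R)-4-{2-[(E)-2-(3,4-dihydroxyphenyl)ethenyl]-4,6-dihydroxyphenyl}-2-(4-hydroxyphenyl)chromane-3,7-diol | Oc1ccc([C@H]2Oc3cc(O)ccc3[C@H](c3c(O)cc(O)cc3/C=C/c3ccc(O)c(O)c3)[C@H]2O)cc1 | target

**Step count**

Total step count: 12. Longest linear sequence: 11 steps (steps 1–8 and 10–12, from 5-bromoresorcinol); step 9 is a one-step side branch.

**Steps most likely to fail**

Step 8 (ring closure). The doubly donor-substituted benzylic epoxide may ionise to a free cation faster than ring A can close. That would allow a hydride shift to a C3 ketone, closure from both faces of C4, or attack by the ring A carbon between the two oxygens. The fallback makes the two bonds of ring C in the opposite order and sets out from 10. Intermolecular Friedel–Crafts opening of the epoxide at C4 by resorcinol, used in large excess in hexafluoroisopropanol, should occur through resorcinol C4 and anti to the epoxide oxygen and give 4-[(1S,2R,3R)-3-[2,4-bis(benzyloxy)-6-bromophenyl]-3-(2,4-dihydroxyphenyl)-1,2-dihydroxypropyl]phenyl pivalate F1. An intramolecular Mitsunobu etherification (PPh3, DIAD, THF) would then form O1–C2 from the ortho phenol with inversion at the benzylic carbinol, the six-membered closure at the benzylic carbon being preferred over activation of the C3 hydroxyl, and give 4-[(2R,3R,4R)-4-[2,4-bis(benzyloxy)-6-bromophenyl]-3,7-dihydroxychroman-2-yl]phenyl pivalate F2. Selective benzylation of the 7-phenol (BnBr, K2CO3, acetone) comes back to the route at 13.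

Step 6 (kinetic-resolution epoxidation). The titanium alkoxide may open the electron-rich aryl epoxide as it forms, and the rate difference between the enantiomers of a hindered aryl carbinol may be too small for a clean resolution, which in any case discards half of the material. The fallback sets out from 8 and takes the stereochemistry from a nucleophilic epoxidation instead. Juliá–Colonna epoxidation (poly-L-leucine, urea–H2O2, DBU, THF) should give 4-{[(2R,3S)-3-[2,4-bis(benzyloxy)-6-bromophenyl]oxiran-2-yl]carbonyl}phenyl pivalate F3, an epoxy ketone that is far less acid-labile than the epoxy alcohol. Chelation-controlled reduction with Zn(BH4)2 (Et2O, −20 °C), which is known to give erythro epoxy alcohols from trans-epoxy ketones, comes back to the route at 10.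

Step 12 (fivefold debenzylation). The electron-rich stilbene may oligomerise or cyclise under the Lewis acid, or the C4–ring D bond may heterolyse, while five benzyl ethers are being cleaved. The fallback sets out from 13 and removes the benzyl groups before the stilbene exists. BCl3 and pentamethylbenzene (CH2Cl2, −78 °C) should give 4-[(2R,3R,4R)-4-(2-bromo-4,6-dihydroxyphenyl)-3,7-dihydroxychroman-2-yl]phenyl pivalate F4. Heck coupling with 3,4-diacetoxystyrene (Pd(OAc)2, P(o-tol)3, Et3N, DMF, 90 °C) would give 4-[(2R,3R,4R)-4-{2-[(E)-3,4-diacetoxystyryl]-4,6-dihydroxyphenyl}-3,7-dihydroxychroman-2-yl]phenyl pivalate F5. Mild methanolysis of the three esters (K2CO3, degassed MeOH, 0 °C, under argon, acidic quench) comes back to the route at the target 18.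

**Further compounds**

F1 | step 8 | 4-[(1S,2R,3R)-3-[2,4-bis(benzyloxy)-6-bromophenyl]-3-(2,4-dihydroxyphenyl)-1,2-dihydroxypropyl]phenyl pivalate | CC(C)(C)C(=O)Oc1ccc(cc1)[C@H](O)[C@H](O)[C@H](c1ccc(O)cc1O)c1c(OCc2ccccc2)cc(OCc2ccccc2)cc1Br
F2 | step 8 | 4-[(2R,3R,4R)-4-[2,4-bis(benzyloxy)-6-bromophenyl]-3,7-dihydroxychroman-2-yl]phenyl pivalate | CC(C)(C)C(=O)Oc1ccc(cc1)[C@H]1Oc2cc(O)ccc2[C@H](c2c(OCc3ccccc3)cc(OCc3ccccc3)cc2Br)[C@H]1O
F3 | step 6 | 4-{[(2R,3S)-3-[2,4-bis(benzyloxy)-6-bromophenyl]oxiran-2-yl]carbonyl}phenyl pivalate | CC(C)(C)C(=O)Oc1ccc(cc1)C(=O)[C@@H]1O[C@H]1c1c(OCc2ccccc2)cc(OCc2ccccc2)cc1Br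
F4 | step 12 | 4-[(2R,3R,4R)-4-(2-bromo-4,6-dihydroxyphenyl)-3,7-dihydroxychroman-2-yl]phenyl pivalate | CC(C)(C)C(=O)Oc1ccc(cc1)[C@H]1Oc2cc(O)ccc2[C@H](c2c(O)cc(O)cc2Br)[C@H]1O
F5 | step 12 | 4-[(2R,3R,4R)-4-{2-[(E)-3,4-diacetoxystyryl]-4,6-dihydroxyphenyl}-3,7-dihydroxychroman-2-yl]phenyl pivalate | CC(C)(C)C(=O)Oc1ccc(cc1)[C@H]1Oc2cc(O)ccc2[C@H](c2c(O)cc(O)cc2/C=C/c2ccc(OC(C)=O)c(OC(C)=O)c2)[C@H]1O
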